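Readings and results were computed with made-up constants; noise was put on by code.

**The question.** How much tris adduct stands in the flask after 1.0 h, and which move after that adds most?

all flasks: starting material 32 mM

|  | reagent | temperature | remark | time |
|---|---|---|---|---|
| midnight | 3 equiv | 70 °C | the very flask that is asked about, followed so far |  |
| winter | 3 equiv | 65 °C | run made earlier |  |
| flask | 3.00 equiv | 70 °C |  | 1.0 h |

- midnight (time / min: tris adduct / %, starting material / %): 3.00: 0.6, 76.7; 6.00: 0, 58.1; 15.0: 2.9, 29.8; 40.0: 8.1, 7.5
- winter (time / min: tris adduct / %, starting material / %): 3.00: 0.2, 81.2; 6.00: 0, 67.4; 15.0: 2.0, 41.5; 40.0: 6.9, 13.2

(scatter of a reading: 0.5 percentage points)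

- birch: change nothing and wait 1.0 h more
- cedar: at 1.0 h take out 90 % of the tris adduct then present, then wait 1.0 h
- oak: at 1.0 h add reagent, 100 % of the amount charged, then wait 1.0 h
- ash: at 1.0 h raise the temperature by 20 K, then wait 1.0 h

* tris adduct, in percent of the starting material first charged, at 1.0 h
* which option adds most tris adduct ("none" when 2 percentage points or less is all one gets) (birch / cedar / oak / ash / none)
* tris adduct present, with what was taken out counted in, in percent of the starting material first charged, after birch
* tris adduct present, with what was taken out counted in, in percent of the starting material first charged, after ash

- for released group the crystals are counted in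
- as a solid, counted per litre of solution: crystals
- tris adduct taken out counts as made
- steps thought possible: crystals <-> released group; reagent + double product -> tris adduct + released group; starting material + reagent -> mono adduct + released group; reagent + mono adduct -> double product + released group; tris adduct <-> isomer of the product
- additions bring no volume worth counting

**Reagent gauge.** The runs read tris adduct and starting material, not reagent, so I tried to read reagent from the starting material. The step that takes starting material also takes reagent. I therefore took the loss rate over the first 3.00 min of the midnight run, 0.0884 /min, as the full-charge rate, a pseudo-first-order rate. In the midnight run, a later loss rate divided by it gives the fraction of reagent left, within the scatter of the readings. Between 15.0 min and 40.0 min the loss rate was 0.0552 /min, so the gauge read 62.4 % around 27.5 min.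

**Plain count.** Each addition takes one reagent, and 3 equiv was charged. Taking the mean of the two readings of that stretch, and counting the starting material gone and two further additions for each tris adduct, leaves 69.2 % of the reagent. The two ways part, the count standing higher. The count is the one that cheats, since it charges nothing for unread forms. I read its gap as further additions worth 20.4 % of the starting material, which I put down to double product or isomer of the product.

**My reckoning.** Carrying the tris adduct's late rise straight on gave 12.3 % at 1.0 h. I then went round once more, letting the gauge fall by the same factor per minute. It came to 42.4 % in the middle of the last stretch and 35.7 % at 1.0 h. Scaling the rise by the reagent gave 10.9 %.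

**The forecast.** It gave 12 % for now, 21 % after birch and 29 % after ash, and it chose oak: “Adding 3 equiv of reagent raises the rate about 3.5-fold, so oak wins”. My figure for now stood below its figure.

**The flask.** It held 8.26 % at 1.0 h. Birch ended at 6.50 % and ash at 16.5 %, and the best move was ash. The gains were −1.8 percentage points for birch, 5.2 points for cedar, 1.7 points for oak and 8.3 points for ash.

    crystals ⇌ released group, rate k1*(cs1 - [released group]) while solid is left; crystals form when [released group] > cs1 (solubility = 0.990 mM, k = 0.00427 /s)
    reagent + double product → tris adduct + released group (k = 0.0124 /M/s, Ea = 84.0 kJ/mol)
    starting material + reagent → mono adduct + released group (k = 0.0165 /M/s, Ea = 64.0 kJ/mol)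
    reagent + mono adduct → double product + released group (k = 0.00566 /M/s, Ea = 86.0 kJ/mol)
    tris adduct ⇌ isomer of the product (K = 16.0, k = 0.00146 /s, Ea = 112 kJ/mol, ΔH = −70.0 kJ/mol)
    (constants at 70 °C)

**Where it went.** At 1.0 h the flask's starting material had a half-life of 19 min by its step with the reagent, which puts the gauge at 41.3 %. The flask still held 38.5 % of its reagent, yet birch lost tris adduct. Without the path to the isomer of the product, both ways, the flask stood at 33.6 % at 1.0 h, a shift of 25 points, bigger than the 7.6 points from holding the reagent; that path is the largest single effect on this figure, not the main reason. In the neighbour charged with 1.80 equiv, the 15 % of starting material left puts the gauge's average over the hour at 59.6 % of its own reagent charge, and that neighbour held 3.01 % tris adduct.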